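Ring B of the target (C5–C6–C7–C8–C9–C10) is a cyclohexane that shares a cis-fused C5–C10 edge with ring A and carries its carbinol at C8, so it is the retron of a Diels–Alder reaction. The C5=C10 alkene of a ring A enal (formyl on C10 as masked methyl, C3 oxygen as controlling stereocentre) adds an (E)-configured C6=C7–C8(CH3)=C9–C11 diene bearing a phenylsulfonyl group on C11. One operation closes ring B, forms C5–C6 and C9–C10 and sets C5, C9 and C10. The C7=C8 alkene is then hydrated, and the sulfone carries in the farnesyl chain, whose terminal methyl is oxidised last.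

Key step: step 6

Remark: the SMILES is taken literally, i.e. (5S,8R,9R,10S) with H-5, the C10 methyl, C11 and the C8 methyl on one face (β) and 8-OH on the other (α), which is a cis-fused decalin; compound 1 is taken as a catalogue compound (it is the baker's yeast reduction product of 2,2-dimethylcyclohexane-1,3-dione).

Numbering: drimane numbering for the bicycles (C1–C10; C11 on C9; C15 = carbon on C10) and polypodane numbering for the C30 compounds (C30 = terminal carbon trans to C20); 5β means H-5 cis to the C10 substituent.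

Step 1
Reactants: 1 (3S)-3-hydroxy-2,2-dimethylcyclohexan-1-one
Product: 2 (3S)-3-[(tert-butyldimethylsilyl)oxy]-2,2-dimethylcyclohexan-1-one
Conditions: TBSCl, imidazole, DMF, 40 °C
Reagents that add atoms: tert-butyldimethylsilyl chloride (TBSCl), CC(C)(C)[Si](C)(C)Cl
Why: Imidazole-mediated O-silylation protects the C3 hydroxyl, whose stereocentre is kept to steer the later cycloaddition.

Step 2
Reactants: 2 (3S)-3-[(tert-butyldimethylsilyl)oxy]-2,2-dimethylcyclohexan-1-one
Product: 3 (3S,6E)-3-[(tert-butyldimethylsilyl)oxy]-6-[(dimethylamino)methylidene]-2,2-dimethylcyclohexan-1-one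
Conditions: tert-butoxybis(dimethylamino)methane, toluene, 110 °C
Reagents that add atoms: tert-butoxybis(dimethylamino)methane (Bredereck's reagent), CN(C)C(OC(C)(C)C)N(C)C
Why: Aminomethylenation (enaminone formation) can occur only at the single α-CH2 group because the other α-carbon is quaternary.

Step 3
Reactants: 3 (3S,6E)-3-[(tert-butyldimethylsilyl)oxy]-6-[(dimethylamino)methylidene]-2,2-dimethylcyclohexan-1-one
Product: 5 (4S)-4-[(tert-butyldimethylsilyl)oxy]-3,3-dimethylcyclohex-1-ene-1-carbaldehyde, via amino allylic alcohol 4 (not isolated)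
Conditions: LiAlH4, Et2O, 0 °C; then 1 M aq. HCl, THF, 0 °C
Reagents that add atoms: water, O
Why: 1,2-Hydride reduction of the vinylogous amide should give the γ-amino allylic alcohol, which on acidification loses water to a conjugated iminium ion and hydrolyses to the enal (net 1,3-carbonyl transposition), the C3 stereocentre not being involved.

Step 4
Reactants: 6 (2E)-3-methylpent-2-en-4-yn-1-ol
Product: 8 {[(2E)-3-methylpent-2-en-4-yn-1-yl]sulfonyl}benzene, via enynyl bromide 7 (not isolated)
Conditions: PPh3, NBS, CH2Cl2, −20 °C; then PhSO2Na, Bu4NI (cat.), DMF, 25 °C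
Reagents that add atoms: sodium benzenesulfinate, [Na+].[O-]S(=O)c1ccccc1
Why: Appel-type bromination of the primary allylic alcohol followed by SN2 S-alkylation of the sulfinate should give the allylic sulfone with the (E)-alkene untouched.

Step 5
Reactants: 8 {[(2E)-3-methylpent-2-en-4-yn-1-yl]sulfonyl}benzene
Product: 9 {[(2E)-3-methylpenta-2,4-dien-1-yl]sulfonyl}benzene
Conditions: H2 (1 atm), Pd/CaCO3 poisoned with Pb(OAc)2 (Lindlar catalyst), quinoline, EtOAc, 25 °C
Reagents that add atoms: none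
Why: Lindlar semihydrogenation should stop the terminal alkyne at the vinyl group and leave the (E)-trisubstituted alkene, giving the diene with CH2SO2Ph in the outside position.

Step 6
Reactants: 5 (4S)-4-[(tert-butyldimethylsilyl)oxy]-3,3-dimethylcyclohex-1-ene-1-carbaldehyde; 9 {[(2E)-3-methylpenta-2,4-dien-1-yl]sulfonyl}benzene
Product: 10 11-(phenylsulfonyl)-3β-[(tert-butyldimethylsilyl)oxy]-5β-drim-7-en-15-al (cis-fused; H-5, CHO on C10 and C11 all β; H-9 α)
Conditions: Me2AlCl (0.5 equiv), CH2Cl2, −78 → −20 °C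
Reagents that add atoms: none
Why: This is a Lewis-acid-catalysed, concerted but asynchronous [4+2] cycloaddition (Diels–Alder reaction) of the Me2AlCl-complexed enal 5 (2π: C5=C10) with the (E)-diene 9 (4π: C6=C7–C8=C9), the closest known type being Lewis-acid-promoted Diels–Alder reactions of cyclohex-1-ene-1-carbaldehydes and 4,4-dimethylcyclohex-2-enones with 1,2-disubstituted butadienes, which give cis-fused octalins. Ring B is closed as a six-membered ring by this intermolecular cycloaddition, suprafacial on both partners, which forms C5–C6 and C9–C10 together and leaves the C7=C8 alkene for the later hydration. C5 and C10 should come out cis because both new bonds are made to one face of the ring alkene, and that face is chosen by the C3 stereocentre: in the half-chair with equatorial OTBS the pseudoaxial C4 methyl shields the face syn to OTBS, so the diene should add anti to it (H-5 and CHO β, as in trans addition to a 5-substituted cyclohexenone). C9 is set by the (E)-geometry of the diene together with the endo orientation of the complexed formyl group, which places C11 cis to the formyl carbon, the future C10 methyl. The step needs regioselectivity (C9 to C10, not to C5), endo selectivity and facial selectivity; the first is secured by the ortho rule for a 1-substituted diene (larger coefficient at C6, which attacks the β-carbon C5) and by sterics, since only the unsubstituted CH2 terminus can reach the neopentyl C5. The sulfone is a poor Lewis base, leaves the aldehyde as the complexation site, is no longer allylic in the product and serves later as the coupling handle.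

Step 7
Reactants: 10 11-(phenylsulfonyl)-3β-[(tert-butyldimethylsilyl)oxy]-5β-drim-7-en-15-al
Product: 12 11-(phenylsulfonyl)-3β-[(tert-butyldimethylsilyl)oxy]-5β-drim-7-ene, via hydrazone 11 (not isolated)
Conditions: N2H4·H2O, EtOH, 80 °C; then KOtBu, DMSO, 25 °C
Reagents that add atoms: none
Why: Wolff–Kishner reduction (hydrazone of the non-enolisable neopentyl aldehyde, then base-induced loss of N2 at room temperature) should turn the angular formyl group into the C10 methyl without touching the silyl ether, alkene or sulfone and without changing a stereocentre.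

Step 8
Reactants: 12 11-(phenylsulfonyl)-3β-[(tert-butyldimethylsilyl)oxy]-5β-drim-7-ene
Product: 14 11-(phenylsulfonyl)-3β-[(tert-butyldimethylsilyl)oxy]-5β-driman-8α-ol, via organomercurial 13 (not isolated)
Conditions: Hg(OAc)2, THF/H2O (1:1), 25 °C; then NaBH4, 3 M aq. NaOH, 0 °C
Reagents that add atoms: water, O
Why: Oxymercuration–demercuration is a Markovnikov anti addition in which water should open the mercurinium ion at the tertiary C8 in the trans-diaxial (Fürst–Plattner) sense from the half-chair that keeps the C9 CH2SO2Ph group pseudoaxial (A1,2 strain with the C8 methyl), so that OH enters trans to C11 (8α, 8R) and NaBH4 then replaces mercury at C7 by hydrogen.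

Step 9
Reactants: 14 11-(phenylsulfonyl)-3β-[(tert-butyldimethylsilyl)oxy]-5β-driman-8α-ol; 15 (2E,6E)-1-bromo-3,7,11-trimethyldodeca-2,6,10-triene (trans,trans-farnesyl bromide)
Product: 16 11-(phenylsulfonyl)-3β-[(tert-butyldimethylsilyl)oxy]-5β-polypoda-13E,17E,21-trien-8α-ol (both C11 epimers)
Conditions: n-BuLi (2.2 equiv), THF/DMPU, −78 °C; then 15, −78 → −20 °C
Reagents that add atoms: none
Why: The α-sulfonyl carbanion of the O,C-dilithiated hydroxy sulfone should displace the primary allylic bromide by SN2 (sulfone alkylation), forming C11–C12 with the E,E geometry of 15 intact; the new C11 centre is irrelevant because the sulfonyl group is removed next.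

Step 10
Reactants: 16 11-(phenylsulfonyl)-3β-[(tert-butyldimethylsilyl)oxy]-5β-polypoda-13E,17E,21-trien-8α-ol
Product: 17 3β-[(tert-butyldimethylsilyl)oxy]-5β-polypoda-13E,17E,21-trien-8α-ol
Conditions: Na/Hg amalgam (6% Na), Na2HPO4, MeOH/THF, −20 → 0 °C
Reagents that add atoms: none
Why: Reductive desulfonylation by electron transfer from sodium amalgam should cleave the C11–S bond without touching the isolated trisubstituted alkenes, the silyl ether or the tertiary alcohol.

Step 11
Reactants: 17 3β-[(tert-butyldimethylsilyl)oxy]-5β-polypoda-13E,17E,21-trien-8α-ol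
Product: 18 3β-[(tert-butyldimethylsilyl)oxy]-5β-polypoda-13E,17E,21E-triene-8α,30-diol
Conditions: SeO2 (0.3 equiv), t-BuOOH (3 equiv), salicylic acid (0.1 equiv), CH2Cl2, 25 °C
Reagents that add atoms: tert-butyl hydroperoxide, CC(C)(C)OO
Why: SeO2-catalysed allylic oxidation (ene reaction, then [2,3]-sigmatropic shift) should take place at the (E)-methyl group of the terminal isopropylidene unit, the most accessible site of such polyprenyl chains, and give the (E)-allylic alcohol.

Step 12
Reactants: 18 3β-[(tert-butyldimethylsilyl)oxy]-5β-polypoda-13E,17E,21E-triene-8α,30-diol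
Product: 19 5β-polypoda-13E,17E,21E-triene-3β,8α,30-triol
Conditions: Bu4NF, THF, 60 °C
Reagents that add atoms: none
Why: Fluoride-induced desilylation should free the hindered C3 hydroxyl without affecting any stereocentre.

Step 13
Reactants: 19 5β-polypoda-13E,17E,21E-triene-3β,8α,30-triol
Product: 20 8α-hydroxy-3-oxo-5β-polypoda-13E,17E,21E-trien-30-al
Conditions: Dess–Martin periodinane (3 equiv), CH2Cl2, 25 °C
Reagents that add atoms: none
Why: Dess–Martin oxidation should convert the secondary C3 alcohol into the ketone and the primary allylic alcohol into the (E)-enal in one operation, the tertiary C8 alcohol being inert.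

Step 14
Reactants: 20 8α-hydroxy-3-oxo-5β-polypoda-13E,17E,21E-trien-30-al
Product: 21 myrrhanone B as drawn, 8α-hydroxy-3-oxo-5β-polypoda-13E,17E,21E-trien-30-oic acid, (5S,8R,9R,10S)
Conditions: NaClO2, NaH2PO4, 2-methylbut-2-ene, t-BuOH/H2O, 0 → 25 °C
Reagents that add atoms: sodium chlorite, [Na+].[O-]Cl=O
Why: Pinnick oxidation should turn the enal into the carboxylic acid without isomerising the alkene or touching the ketone and the tertiary alcohol, 2-methylbut-2-ene scavenging the hypochlorous acid.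

Compound list
1 | (3S)-3-hydroxy-2,2-dimethylcyclohexan-1-one | O=C1CCC[C@H](O)C1(C)C | starting material
2 | (3S)-3-[(tert-butyldimethylsilyl)oxy]-2,2-dimethylcyclohexan-1-one | O=C1CCC[C@H](O[Si](C)(C)C(C)(C)C)C1(C)C | intermediate
3 | (3S,6E)-3-[(tert-butyldimethylsilyl)oxy]-6-[(dimethylamino)methylidene]-2,2-dimethylcyclohexan-1-one | O=C1/C(=C/N(C)C)CC[C@H](O[Si](C)(C)C(C)(C)C)C1(C)C | intermediate
4 | (3S,6E)-3-[(tert-butyldimethylsilyl)oxy]-6-[(dimethylamino)methylidene]-2,2-dimethylcyclohexan-1-ol (C1 epimers, not isolated) | OC1/C(=C/N(C)C)CC[C@H](O[Si](C)(C)C(C)(C)C)C1(C)C | intermediate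
5 | (4S)-4-[(tert-butyldimethylsilyl)oxy]-3,3-dimethylcyclohex-1-ene-1-carbaldehyde | O=CC1=CC(C)(C)[C@@H](O[Si](C)(C)C(C)(C)C)CC1 | intermediate
6 | (2E)-3-methylpent-2-en-4-yn-1-ol | OC/C=C(C)/C#C | starting material
7 | (3E)-5-bromo-3-methylpent-3-en-1-yne (not isolated) | BrC/C=C(C)/C#C | intermediate
8 | {[(2E)-3-methylpent-2-en-4-yn-1-yl]sulfonyl}benzene | O=S(=O)(C/C=C(C)/C#C)c1ccccc1 | intermediate
9 | {[(2E)-3-methylpenta-2,4-dien-1-yl]sulfonyl}benzene | O=S(=O)(C/C=C(C)/C=C)c1ccccc1 | intermediate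
10 | 11-(phenylsulfonyl)-3β-[(tert-butyldimethylsilyl)oxy]-5β-drim-7-en-15-al | O=S(=O)(c3ccccc3)C[C@@H]1[C@@]2(C=O)CC[C@H](O[Si](C)(C)C(C)(C)C)C(C)(C)[C@H]2CC=C1C | intermediate
11 | hydrazone of 10 at C15 (not isolated) | O=S(=O)(c3ccccc3)C[C@@H]1[C@@]2(C=NN)CC[C@H](O[Si](C)(C)C(C)(C)C)C(C)(C)[C@H]2CC=C1C | intermediate
12 | 11-(phenylsulfonyl)-3β-[(tert-butyldimethylsilyl)oxy]-5β-drim-7-ene | O=S(=O)(c3ccccc3)C[C@@H]1[C@@]2(C)CC[C@H](O[Si](C)(C)C(C)(C)C)C(C)(C)[C@H]2CC=C1C | intermediate
13 | 7β-(acetoxymercurio)-11-(phenylsulfonyl)-3β-[(tert-butyldimethylsilyl)oxy]-5β-driman-8α-ol (not isolated) | O=S(=O)(c3ccccc3)C[C@@H]1[C@@]2(C)CC[C@H](O[Si](C)(C)C(C)(C)C)C(C)(C)[C@H]2C[C@H]([Hg]OC(C)=O)[C@@]1(C)O | intermediate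
14 | 11-(phenylsulfonyl)-3β-[(tert-butyldimethylsilyl)oxy]-5β-driman-8α-ol | O=S(=O)(c3ccccc3)C[C@@H]1[C@@]2(C)CC[C@H](O[Si](C)(C)C(C)(C)C)C(C)(C)[C@H]2CC[C@@]1(C)O | intermediate
15 | (2E,6E)-1-bromo-3,7,11-trimethyldodeca-2,6,10-triene | BrC/C=C(C)/CC/C=C(C)/CCC=C(C)C | starting material
16 | 11-(phenylsulfonyl)-3β-[(tert-butyldimethylsilyl)oxy]-5β-polypoda-13E,17E,21-trien-8α-ol (C11 epimers) | CC(C)=CCC/C(C)=C/CC/C(C)=C/CC(S(=O)(=O)c3ccccc3)[C@@H]1[C@@]2(C)CC[C@H](O[Si](C)(C)C(C)(C)C)C(C)(C)[C@H]2CC[C@@]1(C)O | intermediate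
17 | 3β-[(tert-butyldimethylsilyl)oxy]-5β-polypoda-13E,17E,21-trien-8α-ol | CC(C)=CCC/C(C)=C/CC/C(C)=C/CC[C@@H]1[C@@]2(C)CC[C@H](O[Si](C)(C)C(C)(C)C)C(C)(C)[C@H]2CC[C@@]1(C)O | intermediate
18 | 3β-[(tert-butyldimethylsilyl)oxy]-5β-polypoda-13E,17E,21E-triene-8α,30-diol | OC/C(C)=C/CC/C(C)=C/CC/C(C)=C/CC[C@@H]1[C@@]2(C)CC[C@H](O[Si](C)(C)C(C)(C)C)C(C)(C)[C@H]2CC[C@@]1(C)O | intermediate
19 | 5β-polypoda-13E,17E,21E-triene-3β,8α,30-triol | OC/C(C)=C/CC/C(C)=C/CC/C(C)=C/CC[C@@H]1[C@@]2(C)CC[C@H](O)C(C)(C)[C@H]2CC[C@@]1(C)O | intermediate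
20 | 8α-hydroxy-3-oxo-5β-polypoda-13E,17E,21E-trien-30-al | O=C/C(C)=C/CC/C(C)=C/CC/C(C)=C/CC[C@@H]1[C@@]2(C)CCC(=O)C(C)(C)[C@H]2CC[C@@]1(C)O | intermediate
21 | myrrhanone B as drawn, (5S,8R,9R,10S)-8α-hydroxy-3-oxo-5β-polypoda-13E,17E,21E-trien-30-oic acid | C/C(=C\CC/C(C)=C/CC[C@@H]1[C@@]2(C)CCC(=O)C(C)(C)[C@H]2CC[C@@]1(C)O)CC/C=C(\C)C(=O)O | target

Total step count: 14. Longest linear sequence: 12 steps (steps 1–3 and 6–14, from 1 to 21); the diene branch (steps 4 and 5) joins at step 6.

Steps most likely to fail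

Step 6. The cycloaddition must take place at a β-carbon flanked by the quaternary C4. If it is slow, Lewis-acid-induced loss of sulfinate from the dienylic sulfone and oligomerisation of the diene can compete, and regio- or facial selectivity may erode. The fallback sets out from 6 and 5 and comes back at 12; it carries sulfur through the cycloaddition at the sulfide level. Semihydrogenation of 6 (H2, Pd/CaCO3 poisoned with Pb(OAc)2, quinoline) would give (2E)-3-methylpenta-2,4-dien-1-ol F1. PhSSPh/PBu3 would convert it into the more electron-rich, non-ionisable {[(2E)-3-methylpenta-2,4-dien-1-yl]sulfanyl}benzene F2. Its Me2AlCl-promoted Diels–Alder reaction with 5 would give 11-(phenylsulfanyl)-3β-[(tert-butyldimethylsilyl)oxy]-5β-drim-7-en-15-al F3. Wolff–Kishner reduction as in step 7, through the C15 hydrazone F4 (not isolated), would give 11-(phenylsulfanyl)-3β-[(tert-butyldimethylsilyl)oxy]-5β-drim-7-ene F5. Chemoselective S-oxidation ((NH4)6Mo7O24 cat., H2O2, EtOH, 0 °C) would then return to 12.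

Step 8. Water may open the mercurinium ion on the face syn to C11 and give the C8 epimer, or the hindered β-hydroxy organomercurial may revert to the alkene during reduction. The fallback sets out from 12 and comes back at 14. Epoxidation with dimethyldioxirane (acetone, 0 °C) uses an electrophile that, like mercury, takes the more accessible face but delivers oxygen syn instead of anti. It would give 7α,8α-epoxy-11-(phenylsulfonyl)-3β-[(tert-butyldimethylsilyl)oxy]-5β-drimane F6. LiEt3BH (THF, 0 → 25 °C) would open the epoxide by hydride attack at the secondary C7 to give 14.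

Step 11. The allylic oxidation may not discriminate fully between the terminal isopropylidene group and the two internal trisubstituted alkenes, and over-oxidation would cost late material. The fallback sets out from 14 and comes back at 19; it places the oxygen in the chain before the coupling.
- Commercial (2E,6E)-farnesyl acetate with SeO2 (cat.)/t-BuOOH would give (2E,6E,10E)-12-hydroxy-3,7,11-trimethyldodeca-2,6,10-trien-1-yl acetate F7.
- TBSCl/imidazole would give (2E,6E,10E)-12-[(tert-butyldimethylsilyl)oxy]-3,7,11-trimethyldodeca-2,6,10-trien-1-yl acetate F8.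
- K2CO3/MeOH would give (2E,6E,10E)-12-[(tert-butyldimethylsilyl)oxy]-3,7,11-trimethyldodeca-2,6,10-trien-1-ol F9.
- CBr4/PPh3 would give {[(2E,6E,10E)-12-bromo-2,6,10-trimethyldodeca-2,6,10-trien-1-yl]oxy}(tert-butyl)dimethylsilane F10.
- Alkylation of the dianion of 14 with this bromide as in step 9 would give 11-(phenylsulfonyl)-3β,30-bis[(tert-butyldimethylsilyl)oxy]-5β-polypoda-13E,17E,21E-trien-8α-ol F11.
- Desulfonylation as in step 10 would give 3β,30-bis[(tert-butyldimethylsilyl)oxy]-5β-polypoda-13E,17E,21E-trien-8α-ol F12.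
- Bu4NF (THF, 60 °C) would remove both silyl groups and give 19.

Further compounds
F1 | step 6 | (2E)-3-methylpenta-2,4-dien-1-ol | OC/C=C(C)/C=C
F2 | step 6 | {[(2E)-3-methylpenta-2,4-dien-1-yl]sulfanyl}benzene | C=C/C(C)=C/CSc1ccccc1
F3 | step 6 | 11-(phenylsulfanyl)-3β-[(tert-butyldimethylsilyl)oxy]-5β-drim-7-en-15-al | c3ccccc3SC[C@@H]1[C@@]2(C=O)CC[C@H](O[Si](C)(C)C(C)(C)C)C(C)(C)[C@H]2CC=C1C
F4 | step 6 | hydrazone of F3 at C15 (not isolated) | c3ccccc3SC[C@@H]1[C@@]2(C=NN)CC[C@H](O[Si](C)(C)C(C)(C)C)C(C)(C)[C@H]2CC=C1C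
F5 | step 6 | 11-(phenylsulfanyl)-3β-[(tert-butyldimethylsilyl)oxy]-5β-drim-7-ene | c3ccccc3SC[C@@H]1[C@@]2(C)CC[C@H](O[Si](C)(C)C(C)(C)C)C(C)(C)[C@H]2CC=C1C
F6 | step 8 | 7α,8α-epoxy-11-(phenylsulfonyl)-3β-[(tert-butyldimethylsilyl)oxy]-5β-drimane | O=S(=O)(c4ccccc4)C[C@@H]1[C@@]2(C)CC[C@H](O[Si](C)(C)C(C)(C)C)C(C)(C)[C@H]2C[C@H]3O[C@@]13C
F7 | step 11 | (2E,6E,10E)-12-hydroxy-3,7,11-trimethyldodeca-2,6,10-trien-1-yl acetate | CC(=O)OC/C=C(C)/CC/C=C(C)/CC/C=C(C)/CO
F8 | step 11 | (2E,6E,10E)-12-[(tert-butyldimethylsilyl)oxy]-3,7,11-trimethyldodeca-2,6,10-trien-1-yl acetate | CC(=O)OC/C=C(C)/CC/C=C(C)/CC/C=C(C)/CO[Si](C)(C)C(C)(C)C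
F9 | step 11 | (2E,6E,10E)-12-[(tert-butyldimethylsilyl)oxy]-3,7,11-trimethyldodeca-2,6,10-trien-1-ol | OC/C=C(C)/CC/C=C(C)/CC/C=C(C)/CO[Si](C)(C)C(C)(C)C
F10 | step 11 | {[(2E,6E,10E)-12-bromo-2,6,10-trimethyldodeca-2,6,10-trien-1-yl]oxy}(tert-butyl)dimethylsilane | BrC/C=C(C)/CC/C=C(C)/CC/C=C(C)/CO[Si](C)(C)C(C)(C)C
F11 | step 11 | 11-(phenylsulfonyl)-3β,30-bis[(tert-butyldimethylsilyl)oxy]-5β-polypoda-13E,17E,21E-trien-8α-ol (C11 epimers) | CC(C)(C)[Si](C)(C)OC/C(C)=C/CC/C(C)=C/CC/C(C)=C/CC(S(=O)(=O)c3ccccc3)[C@@H]1[C@@]2(C)CC[C@H](O[Si](C)(C)C(C)(C)C)C(C)(C)[C@H]2CC[C@@]1(C)O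
F12 | step 11 | 3β,30-bis[(tert-butyldimethylsilyl)oxy]-5β-polypoda-13E,17E,21E-trien-8α-ol | CC(C)(C)[Si](C)(C)OC/C(C)=C/CC/C(C)=C/CC/C(C)=C/CC[C@@H]1[C@@]2(C)CC[C@H](O[Si](C)(C)C(C)(C)C)C(C)(C)[C@H]2CC[C@@]1(C)O
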